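A direct plan would grow both rings at once on the chain: dimethyl hexadecanedioate A1 would acylate the dianion of 3-methylpentane-2,4-dione A2 twice, alkali would close both acylated ends by intramolecular aldol condensation to the bis-resorcinol A3, and oxidation would give the bis(hydroxyquinone) A4.
One ring of A4 would then be O-methylated to the mono-ether A5, and the missing oxygens would come from a Thiele–Winter acetoxylation to the heptaacetate A6, followed by deacetylation and autoxidation.
Its weakest step would be the twofold aldol ring closure to A3: each end could close in two directions, nothing in the substrate decides between them, and the reaction is untested on such triketones, so the ring closure on which everything rests would be left to chance.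
The second would be the mono-methylation of A4: two identical, remote rings would be told apart by statistics only, so at best about half of the late material would be used per pass, with diol and bis-ether to separate and recycle.
The third would be the acetoxylation and sevenfold deacetylation/autoxidation of the desymmetrised A5: once the rings exist, four steps would add only one methyl group and two oxygens, and strong acid, then base and air, would be the last operations on the most precious compounds.

**Plan of the new route**
The retrosynthesis cuts only the two ring–chain C(sp2)–C(sp3) bonds. The target falls into tetradecanedial (one end masked as a dioxolane) and two chain-free quinones, 5 (methoxy ring A) and 6 (dihydroxy ring B), both already at the final oxidation level.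
The enabling feature: in each ring the chain sits on C3 of a 2-hydroxy-1,4-benzoquinone, the α-carbon of the vinylogous acid HO–C2=C3–C4=O. In 5 and 6 this carbon is the only ring C–H and is C-nucleophilic, so an aldehyde can be attached there by reductive alkylation (Knoevenagel condensation, then hydride transfer).
No ring is built: both quinones come from one phenol (1), whose adjacent OMe and CH3 fix the position of the methyl ether from the first step. Ring B is attached first (step 7), ring A last (step 9).
So there is no ring closure to go astray and no statistical methylation, since the two rings are different before they meet. Nothing is oxidised, acetoxylated or deprotected after the chain is on; the last C–C bond formation delivers the target itself.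

Key step: step 9

Remark: the target is achiral; each hydroxyquinone ring is written in the tautomer of the target structure. Quinone 5 is divided after step 3: one part is converted into 6 in step 4, the other part is kept for step 9.

Step 1
Reactants: 1 3-methoxy-2-methylphenol
Product: 2 2-methoxy-3-methylcyclohexa-2,5-diene-1,4-dione
Conditions: Fremy's salt (KSO3)2NO (2.2 equiv), KH2PO4, H2O/acetone, 0 °C → rt
Reagents that add atoms: Fremy's salt (potassium nitrosodisulfonate), [K+].[K+].[O]N(S(=O)(=O)[O-])S(=O)(=O)[O-]
Why: Teuber oxidation: two equivalents of the nitroxide radical convert a phenol with a free para position into the p-quinone, the new oxygen entering para to OH (the carbon next to OMe); no stereocentre is formed.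

Step 2
Reactants: 2 2-methoxy-3-methylcyclohexa-2,5-diene-1,4-dione
Product: 3 5-methoxy-6-methylbenzene-1,2,4-triyl triacetate
Conditions: Ac2O, conc. H2SO4 (cat.), 0 °C → rt
Reagents that add atoms: acetic anhydride, CC(=O)OC(C)=O
Why: Thiele–Winter acetoxylation: the 2-OMe makes C4=O a vinylogous ester, so acid-activated conjugate addition of acetate goes through the other enone (C1=O, C6=C5) to C5, the 2,5-orientation that methoxy-p-benzoquinone shows, and enolisation and acetylation then give the triacetate; no stereocentre is formed.

Step 3
Reactants: 3 5-methoxy-6-methylbenzene-1,2,4-triyl triacetate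
Product: 5 5-hydroxy-2-methoxy-3-methylcyclohexa-2,5-diene-1,4-dione, via triol 4 (not isolated)
Conditions: 2 M aq NaOH (6 equiv), degassed THF, 0 °C → rt, Ar; then air (O2), rt; 1 M HCl
Reagents that add atoms: none
Why: Saponification of the three aryl acetates under argon gives triol 4, whose autoxidation in alkali should stop at the hydroxy-p-quinone because the product is present as its stabilised anion, which also shields the vinylogous methyl ester from hydroxide until acidification; no stereocentre is formed.

Step 4
Reactants: 5 5-hydroxy-2-methoxy-3-methylcyclohexa-2,5-diene-1,4-dione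
Product: 6 2,5-dihydroxy-3-methylcyclohexa-2,5-diene-1,4-dione
Conditions: 70 % aq HClO4, 1,4-dioxane, rt
Reagents that add atoms: water, O
Why: Acid-catalysed addition–elimination of water at the methoxy-bearing carbon of the vinylogous ester, the usual conversion of methoxy- into hydroxy-p-quinones; the ring C–H next to OH is nucleophilic, not electrophilic, and should be left alone; no stereocentre is formed.

Step 5
Reactants: 7 2-(3-chloropropyl)-1,3-dioxolane; 8 11-bromoundec-1-ene
Product: 10 2-(tetradec-13-en-1-yl)-1,3-dioxolane, via Grignard reagent 9 (not isolated)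
Conditions: Mg, THF, reflux; then 8, Li2CuCl4 (3 mol %), THF, −10 °C → rt
Reagents that add atoms: none
Why: Kochi–Tamura coupling: copper-catalysed substitution of a primary alkyl bromide by a primary alkyl Grignard reagent joins the C11 and C4 pieces, and neither the terminal alkene nor the dioxolane reacts with the Grignard reagent at these temperatures; no stereocentre is formed.

Step 6
Reactants: 10 2-(tetradec-13-en-1-yl)-1,3-dioxolane
Product: 12 13-(1,3-dioxolan-2-yl)tridecanal, via 1,2-diol 11 (not isolated)
Conditions: K2OsO4·2H2O (1 mol %), NaIO4 (4 equiv), 2,6-lutidine, 1,4-dioxane/H2O, rt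
Reagents that add atoms: sodium periodate, [Na+].[O-]I(=O)(=O)=O
Why: Lemieux–Johnson oxidation: catalytic dihydroxylation of the terminal alkene to diol 11 and periodate cleavage remove the terminal CH2 as formaldehyde and leave the C14 aldehyde, while 2,6-lutidine keeps the medium neutral so that the dioxolane survives; the racemic carbinol centre of 11 is destroyed in the same flask.

Step 7
Reactants: 6 2,5-dihydroxy-3-methylcyclohexa-2,5-diene-1,4-dione; 12 13-(1,3-dioxolan-2-yl)tridecanal
Product: 14 3-[13-(1,3-dioxolan-2-yl)tridecyl]-2,5-dihydroxy-6-methylcyclohexa-2,5-diene-1,4-dione, via alkylidene trione 13 (not isolated)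
Conditions: L-proline (20 mol %), diethyl 2,6-dimethyl-1,4-dihydropyridine-3,5-dicarboxylate (Hantzsch ester, 1.2 equiv), CH2Cl2/MeCN, rt, Ar
Reagents that add atoms: none
Why: Three-component organocatalytic reductive alkylation of a hydroxy-p-quinone (Knoevenagel condensation, then hydride transfer from the Hantzsch ester to the alkylidene trione 13), a reaction type established for 2,5-dihydroxy-1,4-benzoquinone and 2-hydroxy-1,4-naphthoquinone with aliphatic aldehydes; C6 is the only ring C–H of 6, so only monoalkylation is possible, the dioxolane should be inert to the weakly acidic, amine-buffered medium, and no stereocentre is formed.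

Step 8
Reactants: 14 3-[13-(1,3-dioxolan-2-yl)tridecyl]-2,5-dihydroxy-6-methylcyclohexa-2,5-diene-1,4-dione
Product: 15 14-(2,5-dihydroxy-4-methyl-3,6-dioxocyclohexa-1,4-dien-1-yl)tetradecanal
Conditions: 2 M aq HCl/THF, rt
Reagents that add atoms: water, O
Why: Acid hydrolysis of the dioxolane sets the second aldehyde free; ring B carries no acid-labile group (the methoxy ring is not yet present), and the aldehyde cannot condense with its own ring because that ring has no C–H left; no stereocentre is formed.

Step 9
Reactants: 15 14-(2,5-dihydroxy-4-methyl-3,6-dioxocyclohexa-1,4-dien-1-yl)tetradecanal; 5 5-hydroxy-2-methoxy-3-methylcyclohexa-2,5-diene-1,4-dione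
Product: 17 2,5-dihydroxy-3-[14-(2-hydroxy-5-methoxy-4-methyl-3,6-dioxocyclohexa-1,4-dien-1-yl)tetradecyl]-6-methylcyclohexa-2,5-diene-1,4-dione (CNP0130251.0), via alkylidene trione 16 (not isolated)
Conditions: 5 (1.2 equiv), L-proline (20 mol %), Hantzsch ester (1.3 equiv), CH2Cl2/MeCN, rt, Ar, slow addition of 15; air on work-up
Reagents that add atoms: none
Why: The proline iminium of aldehyde 15 is attacked by C6 of 5 (the α-carbon of the vinylogous acid HO–C5=C6–C1=O and the only ring C–H), loss of the amine gives the ortho-quinone-methide-type alkylidene trione 16, and 1,4-hydride transfer from the Hantzsch ester to its exocyclic carbon followed by tautomerisation restores the hydroxyquinone with the chain in place. The closest known reaction is the three-component reductive alkylation of 2-hydroxy-1,4-naphthoquinone and of 2,5-dihydroxy-1,4-benzoquinone with aliphatic aldehydes. No ring is closed and no stereocentre is formed; the geometry of the exocyclic double bond of 16 is lost on reduction. The step needs site selectivity, which is secured because ring B of 15 is fully substituted and 5 has a single ring C–H, so exactly one C–C bond can form and it joins two rings that are already different. It also needs the hydride to reduce 16 and not the quinones, which the low reduction potential of hydroxyquinones favours (any hydroquinone is re-oxidised by air on work-up), and it needs 16 to be reduced before a second molecule of 5 adds to it, which excess Hantzsch ester and slow addition of 15 should ensure. The methoxy group should survive because the catalyst is a zwitterionic amino acid and ring A is an electron-rich hydroxyquinone, a poor acceptor for amine addition–elimination.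

**Compound list**
1 | 3-methoxy-2-methylphenol | COc1cccc(O)c1C | starting material
2 | 2-methoxy-3-methylcyclohexa-2,5-diene-1,4-dione | COC1=C(C)C(=O)C=CC1=O | intermediate
3 | 5-methoxy-6-methylbenzene-1,2,4-triyl triacetate | COc1c(C)c(OC(C)=O)c(OC(C)=O)cc1OC(C)=O | intermediate
4 | 5-methoxy-6-methylbenzene-1,2,4-triol | COc1c(C)c(O)c(O)cc1O | intermediate (not isolated)
5 | 5-hydroxy-2-methoxy-3-methylcyclohexa-2,5-diene-1,4-dione (ring A quinone) | COC1=C(C)C(=O)C(O)=CC1=O | intermediate
6 | 2,5-dihydroxy-3-methylcyclohexa-2,5-diene-1,4-dione (ring B quinone) | CC1=C(O)C(=O)C=C(O)C1=O | intermediate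
7 | 2-(3-chloropropyl)-1,3-dioxolane | ClCCCC1OCCO1 | starting material
8 | 11-bromoundec-1-ene | C=CCCCCCCCCCBr | starting material
9 | [3-(1,3-dioxolan-2-yl)propyl]magnesium chloride | Cl[Mg]CCCC1OCCO1 | intermediate (not isolated)
10 | 2-(tetradec-13-en-1-yl)-1,3-dioxolane | C=CCCCCCCCCCCCCC1OCCO1 | intermediate
11 | 14-(1,3-dioxolan-2-yl)tetradecane-1,2-diol (racemic) | OCC(O)CCCCCCCCCCCCC1OCCO1 | intermediate (not isolated)
12 | 13-(1,3-dioxolan-2-yl)tridecanal | O=CCCCCCCCCCCCCC1OCCO1 | intermediate
13 | 2-[13-(1,3-dioxolan-2-yl)tridecylidene]-6-hydroxy-5-methylcyclohex-5-ene-1,3,4-trione (alkene geometry not defined) | CC1=C(O)C(=O)C(=CCCCCCCCCCCCCC2OCCO2)C(=O)C1=O | intermediate (not isolated)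
14 | 3-[13-(1,3-dioxolan-2-yl)tridecyl]-2,5-dihydroxy-6-methylcyclohexa-2,5-diene-1,4-dione | CC1=C(O)C(=O)C(CCCCCCCCCCCCCC2OCCO2)=C(O)C1=O | intermediate
15 | 14-(2,5-dihydroxy-4-methyl-3,6-dioxocyclohexa-1,4-dien-1-yl)tetradecanal | CC1=C(O)C(=O)C(CCCCCCCCCCCCCC=O)=C(O)C1=O | intermediate
16 | 2,5-dihydroxy-3-[14-(5-methoxy-4-methyl-2,3,6-trioxocyclohex-4-en-1-ylidene)tetradecyl]-6-methylcyclohexa-2,5-diene-1,4-dione (alkene geometry not defined) | COC1=C(C)C(=O)C(=O)C(=CCCCCCCCCCCCCCC2=C(O)C(=O)C(C)=C(O)C2=O)C1=O | intermediate (not isolated)
17 | 2,5-dihydroxy-3-[14-(2-hydroxy-5-methoxy-4-methyl-3,6-dioxocyclohexa-1,4-dien-1-yl)tetradecyl]-6-methylcyclohexa-2,5-diene-1,4-dione (CNP0130251.0, achiral) | COC1=C(C)C(=O)C(O)=C(CCCCCCCCCCCCCCC2=C(O)C(=O)C(C)=C(O)C2=O)C1=O | target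

**Step count:** 9 steps in total; longest linear sequence 7 steps (steps 1, 2, 3, 4, 7, 8, 9).

**Steps most likely to fail**

- **Step 9.** The alkylidene intermediate may be captured by a second molecule of 5 faster than by hydride, or the amine catalyst may add to the methoxy-bearing carbon of ring A and displace methoxide. The fallback sets out from 15 (together with 5) and comes back at 17. An amine-free and hydride-free Hooker-type condensation of 5 with 15 (AcOH, a little conc. HCl, 70 °C) would let the alkylidene tautomerise to the conjugated alkenyl hydroxyquinone 2,5-dihydroxy-3-[(13E)-14-(2-hydroxy-5-methoxy-4-methyl-3,6-dioxocyclohexa-1,4-dien-1-yl)tetradec-13-en-1-yl]-6-methylcyclohexa-2,5-diene-1,4-dione F1. Hydrogenation (H2, Pd/C, EtOAc) would saturate the side-chain double bond and reduce the quinones to hydroquinones, and stirring in air would re-oxidise both rings to 17.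

- **Step 7.** The dioxolane may be lost under the acidity of 6 during the condensation, which would free the second aldehyde too early and lead to alkylation at both chain ends by the same quinone. The fallback sets out from 10 and comes back at 15; it carries the second terminus as the acid-stable terminal alkene instead. The acetal of 10 would be hydrolysed first (2 M aq HCl/THF) to pentadec-14-enal F2. Reductive alkylation of 6 with this aldehyde under the conditions of step 7 would give 2,5-dihydroxy-3-methyl-6-(pentadec-14-en-1-yl)cyclohexa-2,5-diene-1,4-dione F3. Lemieux–Johnson cleavage of its terminal alkene (K2OsO4·2H2O cat., NaIO4, 2,6-lutidine, dioxane/H2O) would then give 15.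

- **Step 2.** The acetoxylation may be poorly regioselective, with acetate entering the ring carbon that is 2,5-related to the methyl group and not the one 2,5-related to the methoxy group. The fallback sets out from 1 and comes back at triol 4; it places the two new oxygens by electrophilic substitution. Twofold Duff formylation of 1 (hexamethylenetetramine, CF3CO2H, reflux; then aq HCl) can only strike the positions ortho and para to OH, because the third free position is meta to both oxygens. It would give 4-hydroxy-6-methoxy-5-methylbenzene-1,3-dicarbaldehyde F4. A twofold Dakin oxidation (H2O2, aq NaOH, Ar) would turn both formyl groups into hydroxyls to give 4, which is aerated to 5 as in step 3.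

**Further compounds**
F1 | step 9 | 2,5-dihydroxy-3-[(13E)-14-(2-hydroxy-5-methoxy-4-methyl-3,6-dioxocyclohexa-1,4-dien-1-yl)tetradec-13-en-1-yl]-6-methylcyclohexa-2,5-diene-1,4-dione | COC1=C(C)C(=O)C(O)=C(/C=C/CCCCCCCCCCCCC2=C(O)C(=O)C(C)=C(O)C2=O)C1=O
F2 | step 7 | pentadec-14-enal | C=CCCCCCCCCCCCCC=O
F3 | step 7 | 2,5-dihydroxy-3-methyl-6-(pentadec-14-en-1-yl)cyclohexa-2,5-diene-1,4-dione | CC1=C(O)C(=O)C(CCCCCCCCCCCCCC=C)=C(O)C1=O
F4 | step 2 | 4-hydroxy-6-methoxy-5-methylbenzene-1,3-dicarbaldehyde | COc1c(C)c(O)c(C=O)cc1C=O
A1 | direct plan | dimethyl hexadecanedioate | COC(=O)CCCCCCCCCCCCCCC(=O)OC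
A2 | direct plan | 3-methylpentane-2,4-dione | CC(=O)C(C)C(=O)C
A3 | direct plan | 5,5'-(tetradecane-1,14-diyl)bis(2-methylbenzene-1,3-diol) | Cc1c(O)cc(CCCCCCCCCCCCCCc2cc(O)c(C)c(O)c2)cc1O
A4 | direct plan | 6,6'-(tetradecane-1,14-diyl)bis(2-hydroxy-3-methylcyclohexa-2,5-diene-1,4-dione) | CC1=C(O)C(=O)C(CCCCCCCCCCCCCCC2=CC(=O)C(C)=C(O)C2=O)=CC1=O
A5 | direct plan | 2-hydroxy-6-[14-(5-methoxy-4-methyl-3,6-dioxocyclohexa-1,4-dien-1-yl)tetradecyl]-3-methylcyclohexa-2,5-diene-1,4-dione | COC1=C(C)C(=O)C=C(CCCCCCCCCCCCCCC2=CC(=O)C(C)=C(O)C2=O)C1=O
A6 | direct plan | 5-methoxy-6-methyl-3-[14-(2,3,5,6-tetraacetoxy-4-methylphenyl)tetradecyl]benzene-1,2,4-triyl triacetate | COc1c(C)c(OC(C)=O)c(OC(C)=O)c(CCCCCCCCCCCCCCc2c(OC(C)=O)c(OC(C)=O)c(C)c(OC(C)=O)c2OC(C)=O)c1OC(C)=O
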